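**Retrosynthetic overview**

1. Drimane numbering is used: ring A = C1–C5 and C10 (C4 carries the gem-dimethyl group), ring B = C5–C10 (C6 acyloxy carbon, C7=C8 alkene, C9 carbinol carbon), C11 = carboxyl carbon, C12 = formyl carbon.
2. Target ⇒ tert-butyl ester/dimethyl acetal 22 (acid) ⇒ diol 16 + trienoic acid 20 (Yamaguchi) ⇒ enone 13 (C9 oxygenation with O2 anti to the C10 methyl group, then Luche reduction from the α face).
3. Key disconnection: 13 ⇒ open-chain keto alkylidene β-keto ester 10; one catalytic cascade closes ring A first (C5–C10, conjugate addition creating the quaternary centre) and then ring B (C7=C8, aldol condensation).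
4. Enabling feature: ring B is a 4-oxocyclohex-2-ene-1-carboxylate (Hagemann ester pattern): the oxygen-bearing C6 is read as a ketone whose two α-carbons C5 and C7 are both nucleophilic, and C10=C9(C11)–C8(=O)–C12 is the matching 1,3-dielectrophile, so C8 ends as the alkene carbon that carries C12.
5. 10 ⇒ diketone 5 + β-keto ester 9 (Knoevenagel); 5 ⇒ mesityl oxide 1 + chloro ketal 2 (conjugate addition); 9 ⇒ tert-butyl acetate 6 + methyl dimethoxyacetate 7 (Claisen); 20 ⇒ sorbaldehyde 17 + malonic acid 18.

Key step: step 4

Remark: the target is addressed as the open-chain 9-hydroxy acid–aldehyde shown by the structure; its possible ring–chain equilibrium with a cyclic lactol is assumed not to change the isolated form.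

**Route**

Step 1
Reactants: 1 mesityl oxide (4-methylpent-3-en-2-one); 2 2-(3-chloropropyl)-2-methyl-1,3-dioxolane
Product: 5 4,4-dimethylnonane-2,8-dione, via Grignard reagent 3 (not isolated), via keto ketal 4 (not isolated)
Conditions: Mg, THF, reflux; CuBr·SMe2 (5 mol %), 1, THF, −30 → 0 °C; then 2 M HCl, rt
Reagents that add atoms: water (SMILES: O)
Why: Copper-catalysed 1,4-addition of a primary alkyl Grignard reagent to the β,β-disubstituted enone (Kharasch conjugate addition) creates the quaternary C4, and the acidic work-up hydrolyses the dioxolane (acetal hydrolysis); no stereocentre is formed.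

Step 2
Reactants: 6 tert-butyl acetate; 7 methyl 2,2-dimethoxyacetate
Product: 9 tert-butyl 4,4-dimethoxy-3-oxobutanoate, via lithium enolate 8 (not isolated)
Conditions: 6 (2.1 equiv), LiN(iPr)2 (2.1 equiv), THF, −78 °C; then 7 (1 equiv), −78 → −20 °C; 1 M HCl to pH 4
Reagents that add atoms: none
Why: Crossed Claisen condensation in which the ester 7 acylates the lithium enolate of tert-butyl acetate and the second equivalent of enolate holds the product as its enolate until work-up; no stereocentre is formed.

Step 3
Reactants: 5 4,4-dimethylnonane-2,8-dione; 9 tert-butyl 4,4-dimethoxy-3-oxobutanoate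
Product: 10 tert-butyl 2-(2,2-dimethoxyacetyl)-3,7,7-trimethyl-9-oxodec-2-enoate (E/Z mixture)
Conditions: TiCl4 (2 equiv), pyridine (4 equiv), THF, 0 °C → rt
Reagents that add atoms: none
Why: Knoevenagel condensation under Lehnert conditions (titanium enolate of the β-keto ester adds to the TiCl4-activated ketone, then elimination) should take place at the unhindered C10 methyl ketone and not at the C6 ketone, which is shielded by its neopentyl-type α-carbon; no stereocentre is formed and both alkene isomers (and any deconjugated tautomer) converge in step 4.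

Step 4
Reactants: 10 tert-butyl 2-(2,2-dimethoxyacetyl)-3,7,7-trimethyl-9-oxodec-2-enoate
Product: 13 tert-butyl (1R,4aS,8aS)-2-(dimethoxymethyl)-5,5,8a-trimethyl-4-oxo-1,4,4a,5,6,7,8,8a-octahydronaphthalene-1-carboxylate, via Michael adduct 11 (not isolated), via aldol adduct 12 (not isolated)
Conditions: [Cu(t-Bu-box)](SbF6)2 (10 mol %; the enantiomer that gives the (8aS) product; t-Bu-box = 2,2′-(propane-2,2-diyl)bis(4-tert-butyl-4,5-dihydrooxazole)), (CF3)2CHOH (1 equiv), 4 Å MS, CH2Cl2, 0 °C → rt; then DBU (1.2 equiv), rt, same flask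
Reagents that add atoms: none
Why: Proposed new method: the bis(oxazoline)copper Lewis acid chelates the two carbonyl groups of the alkylidene β-keto ester, the C6 ketone enolises towards C5 and this enol adds to the activated, fully substituted C10 (conjugate addition, ring A by 6-(enolexo)-exo-trig closure through a chair) to give 11, whose chelated C8 ketone is then attacked by the C7 enol of the methyl ketone (aldol addition, ring B by 6-(enolendo)-exo-trig closure) to give 12, and DBU completes the E1cB loss of water to the conjugated enone. The closest known reaction types are the bis(oxazoline)copper-catalysed Mukaiyama–Michael addition of enol silanes to chelating alkylidene malonates and the Michael/aldol condensation (Hagemann and Robinson type) annulation of ketones onto alkylidene 1,3-dicarbonyl compounds; new here are the free ketone enol as donor, the tetrasubstituted acceptor and the closure of both rings of an open chain under catalyst control. The quaternary C10 is the only centre that the catalyst must set: the tert-butyl groups of the ligand are expected to shield one face of the chelated acceptor so that the tethered enol adds to the other [the face is chosen by the ligand enantiomer, and both antipodes are equally available]. C5, α to the ketone, is expected to equilibrate under the Lewis acid and DBU to the more stable trans ring fusion (H anti to the C10 methyl group), and C9 settles with the ester equatorial but is re-formed in step 5 anyway. The step needs site selectivity between the two α-carbons of the ketone and the right order of bond formation, and ring size secures both: only the C5 enol reaches C10 through a six-membered transition state, whereas C7-first addition or aldol-first closure would need eight- or ten-membered rings. The gem-dimethyl group at C4 favours the folded conformer, and the irreversible dehydration draws the reversible conjugate addition and aldol steps forward.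

Step 5
Reactants: 13 tert-butyl (1R,4aS,8aS)-2-(dimethoxymethyl)-5,5,8a-trimethyl-4-oxo-1,4,4a,5,6,7,8,8a-octahydronaphthalene-1-carboxylate
Product: 15 tert-butyl (1S,4aS,8aS)-2-(dimethoxymethyl)-1-hydroxy-5,5,8a-trimethyl-4-oxo-1,4,4a,5,6,7,8,8a-octahydronaphthalene-1-carboxylate, via hydroperoxide 14 (not isolated)
Conditions: Cs2CO3 (0.2 equiv), O2 (1 atm), P(OEt)3 (2 equiv), DMSO–THF, 0 °C → rt
Reagents that add atoms: dioxygen (SMILES: O=O)
Why: The C9–H of this vinylogous β-keto ester is by far the most acidic proton, its extended enolate should take up O2 at C9 (aerobic hydroxylation of 1,3-dicarbonyl-type carbon acids, γ-oxygenation of an enone dienolate, with reduction of the hydroperoxide by the phosphite), and attack on the α face, axial and anti to the axial C10 methyl group, sets the 9α-hydroxyl (1S).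

Step 6
Reactants: 15 tert-butyl (1S,4aS,8aS)-2-(dimethoxymethyl)-1-hydroxy-5,5,8a-trimethyl-4-oxo-1,4,4a,5,6,7,8,8a-octahydronaphthalene-1-carboxylate
Product: 16 tert-butyl (1S,4R,4aS,8aS)-2-(dimethoxymethyl)-1,4-dihydroxy-5,5,8a-trimethyl-1,4,4a,5,6,7,8,8a-octahydronaphthalene-1-carboxylate
Conditions: NaBH4, CeCl3·7H2O, MeOH, −40 → 0 °C
Reagents that add atoms: none
Why: Luche 1,2-reduction of the enone, in which hydride should arrive on the α face, away from the syn-axial methyl groups at C10 and C4, and so give the axial 6β-alcohol (4R).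

Step 7
Reactants: 17 (2E,4E)-hexa-2,4-dienal; 18 malonic acid
Product: 20 (2E,4E,6E)-octa-2,4,6-trienoic acid, via alkylidenemalonic acid 19 (not isolated)
Conditions: pyridine, piperidine (cat.), 90 °C
Reagents that add atoms: none
Why: Knoevenagel–Doebner condensation with decarboxylation, which gives the new alkene in the thermodynamically preferred E geometry; no stereocentre is formed.

Step 8
Reactants: 16 tert-butyl (1S,4R,4aS,8aS)-2-(dimethoxymethyl)-1,4-dihydroxy-5,5,8a-trimethyl-1,4,4a,5,6,7,8,8a-octahydronaphthalene-1-carboxylate; 20 (2E,4E,6E)-octa-2,4,6-trienoic acid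
Product: 22 tert-butyl (1S,4R,4aS,8aS)-2-(dimethoxymethyl)-1-hydroxy-5,5,8a-trimethyl-4-{[(2E,4E,6E)-octa-2,4,6-trienoyl]oxy}-1,4,4a,5,6,7,8,8a-octahydronaphthalene-1-carboxylate, via mixed anhydride 21 (not isolated)
Conditions: 2,4,6-trichlorobenzoyl chloride, Et3N, THF, rt; then 16, DMAP, toluene, rt → 40 °C
Reagents that add atoms: none
Why: Yamaguchi esterification through the mixed anhydride should acylate the secondary allylic 6β-hydroxyl while the tertiary 9-hydroxyl stays inert, with no stereocentre touched and the triene kept all-E.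

Step 9
Reactants: 22 tert-butyl (1S,4R,4aS,8aS)-2-(dimethoxymethyl)-1-hydroxy-5,5,8a-trimethyl-4-{[(2E,4E,6E)-octa-2,4,6-trienoyl]oxy}-1,4,4a,5,6,7,8,8a-octahydronaphthalene-1-carboxylate
Product: 23 ustusoic acid B, (1S,4R,4aS,8aS)-2-formyl-1-hydroxy-5,5,8a-trimethyl-4-{[(2E,4E,6E)-octa-2,4,6-trienoyl]oxy}-1,4,4a,5,6,7,8,8a-octahydronaphthalene-1-carboxylic acid
Conditions: TFA–CH2Cl2–H2O (10:10:1), 0 °C → rt
Reagents that add atoms: water (SMILES: O)
Why: Acid-mediated global deprotection (alkyl–oxygen cleavage of the tert-butyl ester with loss of isobutene, and hydrolysis of the allylic dimethyl acetal) should leave the allylic ester and the tertiary carbinol intact, because their ionisation would place a cation next to the formyl or carboxyl group; no stereocentre is affected.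

**Compound list**

1 | mesityl oxide (4-methylpent-3-en-2-one) | CC(=O)C=C(C)C | starting material
2 | 2-(3-chloropropyl)-2-methyl-1,3-dioxolane | CC1(CCCCl)OCCO1 | starting material
3 | [3-(2-methyl-1,3-dioxolan-2-yl)propyl]magnesium chloride (Grignard reagent, not isolated) | CC1(CCC[Mg]Cl)OCCO1 | intermediate
4 | 4,4-dimethyl-7-(2-methyl-1,3-dioxolan-2-yl)heptan-2-one (keto ketal, not isolated) | CC(=O)CC(C)(C)CCCC1(C)OCCO1 | intermediate
5 | 4,4-dimethylnonane-2,8-dione | CC(=O)CC(C)(C)CCCC(C)=O | intermediate
6 | tert-butyl acetate | CC(=O)OC(C)(C)C | starting material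
7 | methyl 2,2-dimethoxyacetate | COC(OC)C(=O)OC | starting material
8 | lithium 1-tert-butoxyethen-1-olate (lithium enolate of 6, not isolated) | C=C(O[Li])OC(C)(C)C | intermediate
9 | tert-butyl 4,4-dimethoxy-3-oxobutanoate | COC(OC)C(=O)CC(=O)OC(C)(C)C | intermediate
10 | tert-butyl 2-(2,2-dimethoxyacetyl)-3,7,7-trimethyl-9-oxodec-2-enoate (E/Z mixture) | CC(=O)CC(C)(C)CCCC(C)=C(C(=O)OC(C)(C)C)C(=O)C(OC)OC | intermediate
11 | tert-butyl 2-[(1S,2S)-2-acetyl-1,3,3-trimethylcyclohexyl]-4,4-dimethoxy-3-oxobutanoate (Michael adduct, epimers at C2 of the butanoate, not isolated) | CC(=O)[C@H]1C(C)(C)CCC[C@]1(C)C(C(=O)OC(C)(C)C)C(=O)C(OC)OC | intermediate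
12 | tert-butyl (4aS,8aS)-2-(dimethoxymethyl)-2-hydroxy-5,5,8a-trimethyl-4-oxodecahydronaphthalene-1-carboxylate (aldol adduct, C1 and C2 not defined, not isolated) | O=C1CC(O)(C(OC)OC)C(C(=O)OC(C)(C)C)[C@@]2(C)CCCC(C)(C)[C@H]12 | intermediate
13 | tert-butyl (1R,4aS,8aS)-2-(dimethoxymethyl)-5,5,8a-trimethyl-4-oxo-1,4,4a,5,6,7,8,8a-octahydronaphthalene-1-carboxylate (5α-H, 10β-methyl, 9β-ester) | O=C1C=C(C(OC)OC)[C@H](C(=O)OC(C)(C)C)[C@@]2(C)CCCC(C)(C)[C@H]12 | intermediate
14 | tert-butyl (1S,4aS,8aS)-2-(dimethoxymethyl)-1-hydroperoxy-5,5,8a-trimethyl-4-oxo-1,4,4a,5,6,7,8,8a-octahydronaphthalene-1-carboxylate (not isolated) | O=C1C=C(C(OC)OC)[C@](OO)(C(=O)OC(C)(C)C)[C@@]2(C)CCCC(C)(C)[C@H]12 | intermediate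
15 | tert-butyl (1S,4aS,8aS)-2-(dimethoxymethyl)-1-hydroxy-5,5,8a-trimethyl-4-oxo-1,4,4a,5,6,7,8,8a-octahydronaphthalene-1-carboxylate (9α-OH) | O=C1C=C(C(OC)OC)[C@](O)(C(=O)OC(C)(C)C)[C@@]2(C)CCCC(C)(C)[C@H]12 | intermediate
16 | tert-butyl (1S,4R,4aS,8aS)-2-(dimethoxymethyl)-1,4-dihydroxy-5,5,8a-trimethyl-1,4,4a,5,6,7,8,8a-octahydronaphthalene-1-carboxylate (6β-OH, 9α-OH) | O[C@@H]1C=C(C(OC)OC)[C@](O)(C(=O)OC(C)(C)C)[C@@]2(C)CCCC(C)(C)[C@H]12 | intermediate
17 | (2E,4E)-hexa-2,4-dienal (sorbaldehyde) | C/C=C/C=C/C=O | starting material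
18 | malonic acid | OC(=O)CC(=O)O | starting material
19 | 2-[(2E,4E)-hexa-2,4-dien-1-ylidene]propanedioic acid (not isolated) | C/C=C/C=C/C=C(C(=O)O)C(=O)O | intermediate
20 | (2E,4E,6E)-octa-2,4,6-trienoic acid | C/C=C/C=C/C=C/C(=O)O | intermediate
21 | (2E,4E,6E)-octa-2,4,6-trienoic 2,4,6-trichlorobenzoic anhydride (not isolated) | C/C=C/C=C/C=C/C(=O)OC(=O)c1c(Cl)cc(Cl)cc1Cl | intermediate
22 | tert-butyl (1S,4R,4aS,8aS)-2-(dimethoxymethyl)-1-hydroxy-5,5,8a-trimethyl-4-{[(2E,4E,6E)-octa-2,4,6-trienoyl]oxy}-1,4,4a,5,6,7,8,8a-octahydronaphthalene-1-carboxylate | C/C=C/C=C/C=C/C(=O)O[C@@H]1C=C(C(OC)OC)[C@](O)(C(=O)OC(C)(C)C)[C@@]2(C)CCCC(C)(C)[C@H]12 | intermediate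
23 | ustusoic acid B, (1S,4R,4aS,8aS)-2-formyl-1-hydroxy-5,5,8a-trimethyl-4-{[(2E,4E,6E)-octa-2,4,6-trienoyl]oxy}-1,4,4a,5,6,7,8,8a-octahydronaphthalene-1-carboxylic acid | C/C=C/C=C/C=C/C(=O)O[C@@H]1C=C(C=O)[C@](O)(C(=O)O)[C@@]2(C)CCCC(C)(C)[C@H]12 | target

**Step count and risks**

Total step count: 9. Longest linear sequence: 7 steps (1, 3, 4, 5, 6, 8, 9).

Steps most likely to fail:

1. Step 4 (Proposed new method). The enol addition to the fully substituted acceptor carbon may be too slow under catalytic Lewis acid, or the catalyst may discriminate poorly between the two faces of C10. The fallback is stepwise, racemic and followed by resolution, and sets out from 10. KOtBu (1.1 equiv) in t-BuOH–THF should bring about the intramolecular Michael addition of the ketone enolate to the alkylidene β-keto ester and give, after acidification, the racemic Michael adduct F1. Pyrrolidine–AcOH in toluene with azeotropic removal of water then closes ring B by aldol condensation (Hagemann type) to the racemic enone F2. Preparative chromatography on a chiral stationary phase separates the enantiomers, and the (1R,4aS,8aS) enantiomer is 13, where the route is rejoined.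

2. Step 3. Chemoselectivity may be lost, through intramolecular aldol cyclisation of the 1,7-diketone under the titanium conditions or through condensation at the C6 carbonyl group. The fallback masks the C6 ketone from the outset and sets out from 1 and 2. The magnesium enolate of the conjugate addition is trapped with Ac2O instead of being protonated, which gives the enol acetate ketal F3. Mild aqueous acid (PPTS, THF–H2O) removes only the dioxolane and gives the keto enol acetate F4. Lehnert condensation with 9 (TiCl4, pyridine) then has a single ketone to address and gives the alkylidene enol acetate F5. Acid-catalysed methanolysis of the enol acetate (HCl from AcCl in MeOH, 0 °C) frees the C6 ketone and returns 10, where the route is rejoined.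

3. Step 5. Oxygen may be delivered to the wrong carbon (C7 of the extended enolate, or the tertiary C5–H next to the ketone), or over-oxidation may occur. The fallback reverses the order of reduction and hydroxylation and sets out from 13. Luche reduction (NaBH4, CeCl3·7H2O, MeOH) gives the 6β-allylic alcohol F6, which no longer contains a ketone. Its dianion (KN(SiMe3)2, 2.5 equiv, THF, −78 °C; alkoxide plus ester dienolate) is hydroxylated with 2-(phenylsulfonyl)-3-phenyloxaziridine at the α-carbon C9 from the α face (Davis hydroxylation of an ester enolate). This gives diol 16, where the route is rejoined.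

Further compounds

F1 | step 4 | racemic tert-butyl 2-(2-acetyl-1,3,3-trimethylcyclohexyl)-4,4-dimethoxy-3-oxobutanoate (racemate of 11, acetyl and side chain trans) | CC(=O)[C@H]1C(C)(C)CCC[C@]1(C)C(C(=O)OC(C)(C)C)C(=O)C(OC)OC.CC(=O)[C@@H]1C(C)(C)CCC[C@@]1(C)C(C(=O)OC(C)(C)C)C(=O)C(OC)OC
F2 | step 4 | racemic tert-butyl 2-(dimethoxymethyl)-5,5,8a-trimethyl-4-oxo-1,4,4a,5,6,7,8,8a-octahydronaphthalene-1-carboxylate (racemate of 13) | O=C1C=C(C(OC)OC)[C@H](C(=O)OC(C)(C)C)[C@@]2(C)CCCC(C)(C)[C@H]12.O=C1C=C(C(OC)OC)[C@@H](C(=O)OC(C)(C)C)[C@]2(C)CCCC(C)(C)[C@@H]12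
F3 | step 3 | 4,4-dimethyl-7-(2-methyl-1,3-dioxolan-2-yl)hept-2-en-2-yl acetate (enol acetate, geometric isomers) | CC(OC(C)=O)=CC(C)(C)CCCC1(C)OCCO1
F4 | step 3 | 4,4-dimethyl-8-oxonon-2-en-2-yl acetate (enol acetate, geometric isomers) | CC(OC(C)=O)=CC(C)(C)CCCC(C)=O
F5 | step 3 | tert-butyl 9-acetoxy-2-(2,2-dimethoxyacetyl)-3,7,7-trimethyldeca-2,8-dienoate (geometric isomers) | CC(OC(C)=O)=CC(C)(C)CCCC(C)=C(C(=O)OC(C)(C)C)C(=O)C(OC)OC
F6 | step 5 | tert-butyl (1R,4R,4aS,8aS)-2-(dimethoxymethyl)-4-hydroxy-5,5,8a-trimethyl-1,4,4a,5,6,7,8,8a-octahydronaphthalene-1-carboxylate | O[C@@H]1C=C(C(OC)OC)[C@H](C(=O)OC(C)(C)C)[C@@]2(C)CCCC(C)(C)[C@H]12
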